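## Retrosynthetic overview
1. The target comes from its 5,7,3'-tris-MOM ether by acidic unmasking as the last step, so no base touches the molecule once C3 is set.
2. Rings A and B are bought, and ring C is the only ring formed. It is cut at C3–C4 into the ring A formyl carbon, used as a carbene-bound acyl anion, and the benzylic carbon of a ring B o-quinone methide. Both carbons are natively electrophilic, and this closure also sets C3.
3. The o-quinone methide comes from a 2'-O-TIPS benzylic acetate triggered by fluoride. The O1–C2 tether comes from a ring B styrene oxide and 2-hydroxy-4,6-bis(methoxymethoxy)benzaldehyde.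
4. The epoxide comes from a ring B salicylaldehyde and a sulfonium ylide. The 5'-prenyl group comes from a para-Claisen–Cope shift of the 2-O-prenyl ether of 2,3-dihydroxy-4-methoxybenzaldehyde.

In step 7 whichever antipode of the triazolium salt delivers (3R) is taken; the two are equally purchasable, and the first run shows which is needed.

## Route

Step 1
Reactants: 1 2,4,6-trihydroxybenzaldehyde
Product: 2 2-hydroxy-4,6-bis(methoxymethoxy)benzaldehyde
Conditions: MOMCl (2.1 equiv), K2CO3 (3 equiv), acetone, 0 °C to rt
Reagents that add atoms: chloromethyl methyl ether, COCCl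
Why: Williamson-type MOM protection takes the 4-OH and one of the two equivalent ortho OH groups, while the last OH is hydrogen-bonded to the formyl group and stays free at this stoichiometry; no stereocentre is formed.

Step 2
Reactants: 3 2,3-dihydroxy-4-methoxybenzaldehyde
Product: 5 4-methoxy-3-(methoxymethoxy)-2-[(3-methylbut-2-en-1-yl)oxy]benzaldehyde, via mono-MOM ether 4 (not isolated)
Conditions: K2CO3 (3 equiv), MOMCl (1.05 equiv), acetone, 0 °C to rt; then prenyl bromide (1.5 equiv), reflux
Reagents that add atoms: chloromethyl methyl ether, COCCl; prenyl bromide, CC(C)=CCBr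
Why: In this sequential Williamson etherification the non-chelated 3-OH reacts first in the cold, and the formyl-chelated 2-OH is alkylated only on heating with the reactive allylic bromide; no stereocentre is formed.

Step 3
Reactants: 5 4-methoxy-3-(methoxymethoxy)-2-[(3-methylbut-2-en-1-yl)oxy]benzaldehyde
Product: 8 2-hydroxy-4-methoxy-3-(methoxymethoxy)-5-(3-methylbut-2-en-1-yl)benzaldehyde, via ortho-dienone 6 (not isolated), via para-dienone 7 (not isolated)
Conditions: PhNEt2, 190 °C, sealed tube, argon, 3 h
Reagents that add atoms: none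
Why: In this aromatic para-Claisen–Cope rearrangement both ortho positions are blocked, so the first [3,3] shift gives a reverse-prenyl dienone, a second [3,3] shift carries the group to the only free para carbon with the normal prenyl connectivity restored, and tautomerisation frees exactly the 2-OH needed later.

Step 4
Reactants: 8 2-hydroxy-4-methoxy-3-(methoxymethoxy)-5-(3-methylbut-2-en-1-yl)benzaldehyde
Product: 9 4-methoxy-3-(methoxymethoxy)-5-(3-methylbut-2-en-1-yl)-2-[(triisopropylsilyl)oxy]benzaldehyde
Conditions: NaH (1.1 equiv), THF, 0 °C; TIPSCl (1.2 equiv), rt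
Reagents that add atoms: chlorotriisopropylsilane, CC(C)[Si](Cl)(C(C)C)C(C)C
Why: O-silylation of the preformed phenoxide overcomes the chelation, and the doubly ortho-flanked TIPS ether resists base and O-to-O migration yet stays labile to fluoride.

Step 5
Reactants: 9 4-methoxy-3-(methoxymethoxy)-5-(3-methylbut-2-en-1-yl)-2-[(triisopropylsilyl)oxy]benzaldehyde
Product: 10 racemic triisopropyl[3-methoxy-2-(methoxymethoxy)-4-(3-methylbut-2-en-1-yl)-6-(oxiran-2-yl)phenoxy]silane
Conditions: Me3SI (1.5 equiv), KN(SiMe3)2 (1.4 equiv), THF, 0 °C; then 9, 0 °C to rt; used crude after filtration through Et3N-washed silica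
Reagents that add atoms: trimethylsulfonium iodide, C[S+](C)C.[I-]
Why: In this Johnson–Corey–Chaykovsky epoxidation the betaine closes with loss of Me2S faster than the bulky silyl group can migrate, the unactivated prenyl alkene is inert to the ylide, and the new stereocentre is racemic on purpose because it is erased in step 7.

Step 6
Reactants: 10 racemic ring B oxirane; 2 2-hydroxy-4,6-bis(methoxymethoxy)benzaldehyde
Product: 12 racemic 2-[2-formyl-3,5-bis(methoxymethoxy)phenoxy]-1-[4-methoxy-3-(methoxymethoxy)-5-(3-methylbut-2-en-1-yl)-2-(triisopropylsilyloxy)phenyl]ethyl acetate, via benzylic alcohol 11 (not isolated)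
Conditions: 2 (1.3 equiv), Cs2CO3 (0.3 equiv), dry DMF, 70 °C; then Ac2O, Et3N, DMAP (cat.), rt
Reagents that add atoms: acetic anhydride, CC(=O)OC(C)=O
Why: In this base-catalysed SN2 epoxide opening the phenoxide attacks the terminal carbon, because no Lewis acid is present and the ortho OTIPS group shields the benzylic carbon. Excess phenol protonates the alkoxide at once, and DMAP-catalysed acetylation installs the leaving group in the same flask.

Step 7
Reactants: 12 racemic benzylic acetate
Product: 15 (3R)-3-[2-hydroxy-4-methoxy-3-(methoxymethoxy)-5-(3-methylbut-2-en-1-yl)phenyl]-5,7-bis(methoxymethoxy)chroman-4-one, via o-quinone methide 13 (not isolated), via Breslow enaminol 14 (not isolated)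
Conditions: cis-5a,10b-dihydro-2-(pentafluorophenyl)-4H,6H-indeno[2,1-b]-1,2,4-triazolo[4,3-d]-1,4-oxazinium tetrafluoroborate (20 mol %; whichever enantiomer gives the 3R ketone), CsF (1.2 equiv, added last in portions), 18-crown-6 (1.2 equiv), 4 Å MS, THF, −20 °C; cold pH 5 buffer work-up
Reagents that add atoms: none
Why: Proposed new method: fluoride removes the TIPS group and the electron-rich phenoxide expels acetate to give E-o-quinone methide 13 with an electrophilic exocyclic carbon, while the chiral triazolylidene adds to the formyl group and after proton shift gives Breslow enaminol 14, whose former carbonyl carbon is an acyl anion equivalent; 6-exo-trig attack of that carbon on the methide carbon rearomatises ring B and closes ring C, and proton transfer with loss of the carbene gives the ketone, with C3 fixed in the C–C bond-forming event because the indane wall leaves one enaminol face open to the tethered methide (racemic 12 converges because its stereocentre is erased in 13); the closest known reaction types are the enantioselective intramolecular Stetter reaction to 3-substituted chroman-4-ones, the carbene-catalysed acylation of fluoride-released o-quinone methides to alpha-aryl ketones, and the carbene-catalysed 1,6-addition of aldehydes to p-quinone methides.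

Step 8
Reactants: 15 (3R)-tris-MOM isoflavanone
Product: 16 (3R)-3-[2,3-dihydroxy-4-methoxy-5-(3-methylbut-2-en-1-yl)phenyl]-5,7-dihydroxychroman-4-one (target)
Conditions: HCl (1.25 M in MeOH), THF, 25 °C, 8 h; evaporation below 25 °C, acid-washed silica, ee checked by chiral HPLC
Reagents that add atoms: none
Why: Acid-catalysed acetal solvolysis removes all three aryl MOM groups, the prenyl group has no ortho OH to cyclise onto, the ketone becomes chelated by the freed 5-OH and is deactivated towards enolisation and hemiketal dehydration, and the absence of base keeps the C3 configuration intact.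

## Compound list
1 | 2,4,6-trihydroxybenzaldehyde | O=Cc1c(O)cc(O)cc1O | starting material
2 | 2-hydroxy-4,6-bis(methoxymethoxy)benzaldehyde | O=Cc1c(O)cc(OCOC)cc1OCOC | intermediate
3 | 2,3-dihydroxy-4-methoxybenzaldehyde | COc1ccc(C=O)c(O)c1O | starting material
4 | 2-hydroxy-4-methoxy-3-(methoxymethoxy)benzaldehyde | COCOc1c(O)c(C=O)ccc1OC | intermediate
5 | 4-methoxy-3-(methoxymethoxy)-2-[(3-methylbut-2-en-1-yl)oxy]benzaldehyde | COCOc1c(OCC=C(C)C)c(C=O)ccc1OC | intermediate
6 | racemic 4-methoxy-5-(methoxymethoxy)-5-(2-methylbut-3-en-2-yl)-6-oxocyclohexa-1,3-diene-1-carbaldehyde | O=CC1=CC=C(OC)C(OCOC)(C(C)(C)C=C)C1=O | intermediate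
7 | racemic 4-methoxy-5-(methoxymethoxy)-3-(3-methylbut-2-en-1-yl)-6-oxocyclohexa-1,4-diene-1-carbaldehyde | O=CC1=CC(CC=C(C)C)C(OC)=C(OCOC)C1=O | intermediate
8 | 2-hydroxy-4-methoxy-3-(methoxymethoxy)-5-(3-methylbut-2-en-1-yl)benzaldehyde | COCOc1c(O)c(C=O)cc(CC=C(C)C)c1OC | intermediate
9 | 4-methoxy-3-(methoxymethoxy)-5-(3-methylbut-2-en-1-yl)-2-[(triisopropylsilyl)oxy]benzaldehyde | COCOc1c(O[Si](C(C)C)(C(C)C)C(C)C)c(C=O)cc(CC=C(C)C)c1OC | intermediate
10 | racemic triisopropyl[3-methoxy-2-(methoxymethoxy)-4-(3-methylbut-2-en-1-yl)-6-(oxiran-2-yl)phenoxy]silane | COCOc1c(O[Si](C(C)C)(C(C)C)C(C)C)c(C2CO2)cc(CC=C(C)C)c1OC | intermediate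
11 | racemic 2-{2-hydroxy-2-[4-methoxy-3-(methoxymethoxy)-5-(3-methylbut-2-en-1-yl)-2-(triisopropylsilyloxy)phenyl]ethoxy}-4,6-bis(methoxymethoxy)benzaldehyde | COCOc1c(O[Si](C(C)C)(C(C)C)C(C)C)c(C(O)COc2cc(OCOC)cc(OCOC)c2C=O)cc(CC=C(C)C)c1OC | intermediate
12 | racemic acetate of 11 | COCOc1c(O[Si](C(C)C)(C(C)C)C(C)C)c(C(COc2cc(OCOC)cc(OCOC)c2C=O)OC(C)=O)cc(CC=C(C)C)c1OC | intermediate
13 | 2-{(2E)-2-[4-methoxy-5-(methoxymethoxy)-3-(3-methylbut-2-en-1-yl)-6-oxocyclohexa-2,4-dien-1-ylidene]ethoxy}-4,6-bis(methoxymethoxy)benzaldehyde | O=C1C(OCOC)=C(OC)C(CC=C(C)C)=C/C1=C\COc2cc(OCOC)cc(OCOC)c2C=O | intermediate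
14 | Breslow enaminol formed from the formyl group of 13 and the cis-fused triazolylidene (hand of the carbene not drawn) | Fc1c(F)c(F)c(c(F)c1F)N2C(=C(O)c6c(OCOC)cc(OCOC)cc6OC/C=C7\C=C(CC=C(C)C)C(OC)=C(OCOC)C7=O)N3C4C(Cc5ccccc45)OCC3=N2 | intermediate
15 | (3R)-3-[2-hydroxy-4-methoxy-3-(methoxymethoxy)-5-(3-methylbut-2-en-1-yl)phenyl]-5,7-bis(methoxymethoxy)chroman-4-one | COc1c(CC=C(C)C)cc([C@@H]2COc3cc(OCOC)cc(OCOC)c3C2=O)c(O)c1OCOC | intermediate
16 | (3R)-5,7,2',3'-tetrahydroxy-4'-methoxy-5'-prenylisoflavanone (CNP0141716.1) | COc1c(CC=C(C)C)cc([C@@H]2COc3cc(O)cc(O)c3C2=O)c(O)c1O | target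

## Step count and risks
Total step count: 8. Longest linear sequence: 7 (steps 2 to 8, from 3 to 16).

**Most likely to fail, first: step 7.**
- The di-ortho-alkoxy, electron-rich aldehyde may take up the bulky carbene slowly.
- 13 may tautomerise to the styryl aryl ether or alkylate the carbene.
- Fluoride or acetate may erode the ee.

The fallback separates ring closure from stereocontrol while keeping the same C3–C4 bond construction. It sets out from 12. Ring C is closed with the small achiral carbene from 3-benzyl-5-(2-hydroxyethyl)-4-methylthiazolium chloride (CsF, THF, rt) to give racemic tris-MOM isoflavanone F1. LiN(SiMe3)2 (2.2 equiv) and Me3SiCl in THF at −78 °C convert it into the 4-(trimethylsilyloxy)-2H-chromene 2'-O-trimethylsilyl ether F2. Catalytic enantioselective protonation follows, using 3,3'-bis(2,4,6-triisopropylphenyl)-1,1'-binaphthalene-2,2'-diyl N-(trifluoromethylsulfonyl)thiophosphoramide (5 mol %; whichever enantiomer leads to the 3R series) and PhOH (1.1 equiv) in toluene. This gives the (3R)-2'-O-trimethylsilyl ketone F3. A wash with aqueous citric acid removes the aryl silyl group, and the route is rejoined at 15.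

**Second: step 6.** The para-methoxy-stabilised epoxide may be attacked at the benzylic carbon, may rearrange to the arylacetaldehyde, or may lose the TIPS group at 70 °C. The fallback avoids the epoxide and makes the ether under neutral conditions. It sets out from 9. Addition of (iPrO)Me2SiCH2MgCl (THF, 0 °C) gives the racemic beta-hydroxysilane F4. Fluoride-free Tamao oxidation (H2O2, KHCO3, THF/MeOH) gives the racemic 1-arylethane-1,2-diol F5. Its primary OH is coupled with 2 in a Mitsunobu reaction (PPh3, DIAD, toluene, 0 °C). The route is rejoined at 11, which is acetylated as in the second half of step 6.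

**Third: step 3.** The ipso-formyl dienone pathway can lose the formyl group, and prenyl ethers can fragment to 4 and isoprene at 190 °C. The fallback replaces the sigmatropic shift by halogenation and cross-coupling. It sets out from 4, isolated by stopping step 2 before prenyl bromide is added. NIS in MeCN iodinates the position para to the free OH and ortho to OMe, giving 2-hydroxy-5-iodo-4-methoxy-3-(methoxymethoxy)benzaldehyde F6. Stille coupling with tributyl(3-methylbut-2-en-1-yl)stannane (Pd(PPh3)4, DMF, 90 °C) rejoins the route at 8.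

Further compounds
F1 | step 7 | racemic 3-[2-hydroxy-4-methoxy-3-(methoxymethoxy)-5-(3-methylbut-2-en-1-yl)phenyl]-5,7-bis(methoxymethoxy)chroman-4-one | COc1c(CC=C(C)C)cc(C2COc3cc(OCOC)cc(OCOC)c3C2=O)c(O)c1OCOC
F2 | step 7 | 3-[4-methoxy-3-(methoxymethoxy)-5-(3-methylbut-2-en-1-yl)-2-(trimethylsilyloxy)phenyl]-5,7-bis(methoxymethoxy)-4-(trimethylsilyloxy)-2H-chromene | COc1c(CC=C(C)C)cc(C2=C(O[Si](C)(C)C)c3c(OCOC)cc(OCOC)cc3OC2)c(O[Si](C)(C)C)c1OCOC
F3 | step 7 | (3R)-3-[4-methoxy-3-(methoxymethoxy)-5-(3-methylbut-2-en-1-yl)-2-(trimethylsilyloxy)phenyl]-5,7-bis(methoxymethoxy)chroman-4-one | COc1c(CC=C(C)C)cc([C@@H]2COc3cc(OCOC)cc(OCOC)c3C2=O)c(O[Si](C)(C)C)c1OCOC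
F4 | step 6 | racemic 2-[dimethyl(propan-2-yloxy)silyl]-1-[4-methoxy-3-(methoxymethoxy)-5-(3-methylbut-2-en-1-yl)-2-(triisopropylsilyloxy)phenyl]ethanol | COCOc1c(O[Si](C(C)C)(C(C)C)C(C)C)c(C(O)C[Si](C)(C)OC(C)C)cc(CC=C(C)C)c1OC
F5 | step 6 | racemic 1-[4-methoxy-3-(methoxymethoxy)-5-(3-methylbut-2-en-1-yl)-2-(triisopropylsilyloxy)phenyl]ethane-1,2-diol | COCOc1c(O[Si](C(C)C)(C(C)C)C(C)C)c(C(O)CO)cc(CC=C(C)C)c1OC
F6 | step 3 | 2-hydroxy-5-iodo-4-methoxy-3-(methoxymethoxy)benzaldehyde | COCOc1c(O)c(C=O)cc(I)c1OC
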